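**Assumptions.** 5‑Iodo‑2‑methylpent‑2‑ene and 2‑methylpent‑4‑en‑2‑ol are treated as catalogue chemicals. Compounds 4–6 are carried as 1:1 epimers at the future carbinol carbon, and steps 6–7 correct this.

## Retrosynthetic overview

1. The two tertiary carbinols come last, from a double Markovnikov hydration of bis‑alkene 18.
2. Key disconnection: the central CH2–CH2 bond and the enone C=O form together when primary iodide 11 adds to exocyclic diene 17 under light in DMSO.
3. Left half 11 comes from (S)‑carvone. The carvone ring is kept, the quaternary carbon is set by double alkylation, isopropenyl is converted to O, the oxepane is closed, and the ketone is then methylenated and hydroborated.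
4. Right half 17 also comes from (S)‑carvone. The carvone ring is kept, C6 is tert‑alkylated, RCM closes the second carbocycle, and the ketone is methylenated.
5. Ring order: the two carvone rings are bought, the oxepane forms in step 5, and the gem‑dimethyl ring forms in step 14.

## Route

### Left half (steps 1–10)

**Step 1**
- Reactants: 1, (S)‑(+)‑carvone
- Product: 2, 6‑methylcarvone (C6 epimers)
- Conditions: LDA, THF, –78 °C; MeI, –78→0 °C
- Reagents that add atoms: iodomethane, CI
- Why: Kinetic α′‑enolate alkylation; the C6 epimer ratio does not matter because C6 is re‑enolised in step 2.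

**Step 2**
- Reactants: 2
- Product: 3, (5R,6R)‑2,6‑dimethyl‑6‑(4‑methylpent‑3‑enyl)‑5‑isopropenylcyclohex‑2‑enone (6‑Me cis to isopropenyl)
- Conditions: LDA, THF, –78→0 °C; DMPU, 5‑iodo‑2‑methylpent‑2‑ene, –78 °C→rt
- Reagents that add atoms: 5‑iodo‑2‑methylpent‑2‑ene, CC(C)=CCCI
- Why: Enolate alkylation in which the electrophile enters anti to the carvone isopropenyl group, so the bought stereocentre fixes the quaternary carbon.

**Step 3**
- Reactants: 3
- Product: 4, side‑chain 3,3‑dimethyloxirane (1:1 at the oxirane CH)
- Conditions: mCPBA (1.0 equiv), NaHCO3, CH2Cl2, 0 °C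
- Reagents that add atoms: mCPBA, O=C(OO)c1cccc(Cl)c1
- Why: Prilezhaev epoxidation picks the most electron‑rich (trisubstituted) alkene; the uncontrolled CH–O centre is erased and reset in steps 6–7.

**Step 4**
- Reactants: 4
- Product: 5, (1S,2R)‑2‑[2‑(3,3‑dimethyloxiran‑2‑yl)ethyl]‑2,4‑dimethyl‑3‑oxocyclohex‑4‑enyl acetate
- Conditions: O3, CH2Cl2/MeOH, –78 °C (Sudan III end point); then Ac2O, Et3N, DMAP, 0→40 °C
- Reagents that add atoms: ozone, [O-][O+]=O; acetic anhydride, CC(=O)OC(C)=O
- Why: Selective ozonolysis of the isopropenyl group, then Criegee rearrangement of the α‑methoxy perester, replaces C–C by C–O with retention of configuration.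

**Step 5**
- Reactants: 5
- Product: 6, trans‑fused 3‑hydroxy‑2,2,5a,7‑tetramethyl‑hexahydro‑1‑benzoxepin‑6‑one (5aR,9aS; C3 epimers)
- Conditions: K2CO3, MeOH, 0 °C (brief); then CSA (10 mol %), CH2Cl2/HFIP, 0 °C
- Reagents that add atoms: none
- Why: After methanolysis, acid‑catalysed 7‑endo epoxide opening at the cation‑stabilising tertiary carbon closes the oxepane, and the quaternary α‑carbon rules out E1cB loss of the β‑oxygen.

**Step 6**
- Reactants: 6
- Product: 7, (5aR,9aS)‑2,2,5a,7‑tetramethyl‑tetrahydro‑1‑benzoxepine‑3,6‑dione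
- Conditions: Dess–Martin periodinane, NaHCO3, CH2Cl2, rt
- Reagents that add atoms: none
- Why: Dess–Martin oxidation converges both carbinol epimers to a single ketone.

**Step 7**
- Reactants: 7
- Product: 8, (3S,5aR,9aS)‑3‑hydroxy‑2,2,5a,7‑tetramethyl‑hexahydro‑1‑benzoxepin‑6‑one
- Conditions: NaBH4, MeOH/CH2Cl2, –78→–40 °C
- Reagents that add atoms: none
- Why: Substrate‑controlled reduction in which the twist‑chair oxepanone carries a pseudo‑axial C2 methyl that blocks the α face, so hydride adds from the β face to give the 3S alcohol while the hindered conjugated ketone survives.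

**Step 8**
- Reactants: 8
- Product: 9, (3S,5aS,9aS)‑2,2,5a,7‑tetramethyl‑6‑methylidene‑octahydro‑1‑benzoxepin‑3‑ol (exocyclic/endocyclic diene)
- Conditions: Ph3PCH3Br, KOt‑Bu (4 equiv), toluene, 90 °C
- Reagents that add atoms: methyltriphenylphosphonium bromide, C[P+](c1ccccc1)(c1ccccc1)c1ccccc1.[Br-]
- Why: Wittig methylenation under forcing hindered‑ketone conditions; the alkoxide is a spectator.

**Step 9**
- Reactants: 9
- Product: 10, (3S,5aS,6R,9aS)‑6‑(hydroxymethyl)‑2,2,5a,7‑tetramethyl‑octahydro‑1‑benzoxepin‑3‑ol
- Conditions: 9‑BBN (3 equiv), THF, 50 °C; then NaOH, H2O2, 0 °C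
- Reagents that add atoms: hydrogen peroxide, OO
- Why: Hydroboration–oxidation of the terminal alkene, with H delivered to the ring carbon from the face opposite the axial angular methyl, which places the CH2OH arm equatorial.

**Step 10**
- Reactants: 10
- Product: 11, the corresponding 6‑(iodomethyl) compound
- Conditions: I2, PPh3, imidazole, CH2Cl2, 0 °C
- Reagents that add atoms: iodine, II
- Why: Appel iodination is selective for the primary alcohol over the neopentylic secondary one.

### Right half (steps 11–15)

**Step 11**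
- Reactants: 12, 2‑methylpent‑4‑en‑2‑ol
- Product: 13, 4‑chloro‑4‑methylpent‑1‑ene
- Conditions: conc. HCl, 0 °C→rt
- Reagents that add atoms: hydrogen chloride, Cl
- Why: SN1 chlorination of a tertiary alcohol; the monosubstituted alkene is inert.

**Step 12**
- Reactants: 1
- Product: 14, carvone kinetic (cross‑conjugated) TMS dienol ether
- Conditions: LDA, THF, –78 °C; TMSCl
- Reagents that add atoms: chlorotrimethylsilane, C[Si](C)(C)Cl
- Why: Kinetic α′‑deprotonation followed by O‑silylation.

**Step 13**
- Reactants: 14 and 13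
- Product: 15, (5S,6S)‑2‑methyl‑6‑(2‑methylpent‑4‑en‑2‑yl)‑5‑isopropenylcyclohex‑2‑enone (trans)
- Conditions: TiCl4 (1.05 equiv), CH2Cl2, –78→–45 °C
- Reagents that add atoms: none
- Why: Reetz α‑tert‑alkylation (SN1 capture of the tertiary cation by the silyl enol ether) anti to isopropenyl; this epimerisable centre is finally set in step 16.

**Step 14**
- Reactants: 15
- Product: 16, (4aS,8aS)‑2,5,8,8‑tetramethyl‑4a,7,8,8a‑tetrahydronaphthalen‑1(4H)‑one
- Conditions: Grubbs II (5 mol %), CH2Cl2, 40 °C
- Reagents that add atoms: none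
- Why: Ring‑closing metathesis of a vinyl and a 1,1‑disubstituted alkene gives the trisubstituted cyclohexene with loss of ethylene.

**Step 15**
- Reactants: 16
- Product: 17, (4aS,8aS)‑2,5,8,8‑tetramethyl‑1‑methylidene‑1,4,4a,7,8,8a‑hexahydronaphthalene
- Conditions: Ph3PCH3Br, KOt‑Bu, toluene, 80 °C
- Reagents that add atoms: methyltriphenylphosphonium bromide, C[P+](c1ccccc1)(c1ccccc1)c1ccccc1.[Br-]
- Why: Wittig methylenation of the enone carbonyl gives the 1,3‑diene acceptor.

### Coupling and endgame (steps 16–17)

**Step 16**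
- Reactants: 11 and 17 (1.5 equiv)
- Product: 18, coupled cis‑fused 2‑methyl‑3‑alkyl enone that still carries both trisubstituted alkenes
- Conditions: 10‑phenylphenothiazine (5 mol %), 2,6‑lutidine, DMSO, 390 nm LED, 25 °C; then DBU, 45 °C
- Reagents that add atoms: dimethyl sulfoxide, CS(C)=O (oxygen atom)
- Why: Proposed new method: a 1,4‑keto‑alkylation of a 1,3‑diene in which the excited photocatalyst reduces the C–I bond, the primary radical adds to the exocyclic CH2, the allyl radical is oxidised by the catalyst radical cation (or takes iodine by atom transfer), DMSO adds reversibly at the tertiary terminus but productively at the secondary one, base collapses that alkoxysulfonium (Kornblum) to the tetrasubstituted enone, and DBU then equilibrates the γ‑CH to the cis ring fusion, which relieves A1,3 strain between the new chain and the CMe2 carbon; the closest known reactions are photoredox keto‑alkylation of styrenes in DMSO and three‑component radical–polar carbofunctionalisation of dienes.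

**Step 17**
- Reactants: 18
- Product: 19, the target
- Conditions: Co(acac)2 (25 mol %), PhSiH3, O2 (1 atm), THF/i‑PrOH, 0 °C→rt; then PPh3
- Reagents that add atoms: dioxygen, O=O
- Why: Mukaiyama hydration (MHAT, then O2 capture) of both trisubstituted alkenes, with O2 approaching anti to the axial angular methyl in the left ring and from the convex face of the cis‑decalin in the right ring, while the tetrasubstituted enone is too hindered for hydrogen‑atom transfer.

## Compound list

| No. | Name | SMILES | Role |
|---|---|---|---|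
| 1 | (S)‑(+)‑carvone | `CC1=CC[C@@H](CC1=O)C(C)=C` | starting material |
| 2 | 6‑methylcarvone (C6 epimers) | `O=C1C(C)[C@@H](C(C)=C)CC=C1C` | intermediate |
| 3 | (5R,6R)‑6‑homoprenyl‑6‑methylcarvone | `O=C1[C@](C)(CCC=C(C)C)[C@@H](C(C)=C)CC=C1C` | intermediate |
| 4 | side‑chain epoxide of 3 | `O=C1[C@](C)(CCC2OC2(C)C)[C@@H](C(C)=C)CC=C1C` | intermediate |
| 5 | epoxy acetate | `O=C1[C@](C)(CCC2OC2(C)C)[C@@H](OC(C)=O)CC=C1C` | intermediate |
| 6 | oxepane enone, C3‑OH epimers | `O=C1[C@]2(C)CCC(O)C(C)(C)O[C@H]2CC=C1C` | intermediate |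
| 7 | oxepan‑3‑one enone | `O=C1[C@]2(C)CCC(=O)C(C)(C)O[C@H]2CC=C1C` | intermediate |
| 8 | (3S)‑hydroxy oxepane enone | `O=C1[C@]2(C)CC[C@H](O)C(C)(C)O[C@H]2CC=C1C` | intermediate |
| 9 | methylidene diene | `C=C1[C@]2(C)CC[C@H](O)C(C)(C)O[C@H]2CC=C1C` | intermediate |
| 10 | primary alcohol | `OC[C@H]1[C@]2(C)CC[C@H](O)C(C)(C)O[C@H]2CC=C1C` | intermediate |
| 11 | primary iodide | `IC[C@H]1[C@]2(C)CC[C@H](O)C(C)(C)O[C@H]2CC=C1C` | intermediate |
| 12 | 2‑methylpent‑4‑en‑2‑ol | `CC(C)(O)CC=C` | starting material |
| 13 | 4‑chloro‑4‑methylpent‑1‑ene | `CC(C)(Cl)CC=C` | intermediate |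
| 14 | carvone TMS dienol ether | `CC1=CC[C@H](C(C)=C)C=C1O[Si](C)(C)C` | intermediate |
| 15 | (5S,6S)‑6‑(2‑methylpent‑4‑en‑2‑yl)carvone | `O=C1C(C)=CC[C@H](C(C)=C)[C@H]1C(C)(C)CC=C` | intermediate |
| 16 | bicyclic dienone (trans) | `O=C1C(C)=CC[C@@H]2C(C)=CCC(C)(C)[C@@H]12` | intermediate |
| 17 | bicyclic triene | `C=C1C(C)=CC[C@@H]2C(C)=CCC(C)(C)[C@@H]12` | intermediate |
| 18 | coupled enone, bis‑alkene (cis) | `CC1=C(CC[C@H]2[C@]3(C)CC[C@H](O)C(C)(C)O[C@H]3CC=C2C)[C@@H]2[C@H](CC1=O)C(C)=CCC2(C)C` | intermediate |
| 19 | target | `CC1=C(CC[C@H]2[C@]3(C)CC[C@H](O)C(C)(C)O[C@H]3CC[C@]2(C)O)[C@@H]2[C@H](CC1=O)[C@@](C)(O)CCC2(C)C` | target |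

## Step count

- Total steps: 17
- Longest linear sequence: 12 (steps 1–10, 16, 17)

## Steps most likely to fail

1. **Step 16 (new photochemical keto‑alkylation).** Risks are slow C–I reduction, proton loss from the allyl cation to a triene, or incomplete Kornblum collapse.
2. **Step 5 (7‑endo versus 6‑exo epoxide opening).** Fallback: close the ring by C–C bond formation instead. Alkylate 2 with allyl bromide, convert isopropenyl to OH as in step 4, etherify with 2‑methylbut‑3‑en‑2‑yl trichloroacetimidate, and close the oxepene by RCM. Epoxidation anti to the angular methyl followed by LiEt3BH opening at the less hindered carbon then gives 8 directly.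
3. **Step 13 (SN1 tert‑alkylation; hydride shifts in the cation or attack on the isopropenyl group).** Fallback: make the same bond by radical chemistry. Run an aldol of the carvone lithium enolate with acetone, convert the tertiary alcohol to its cesium oxalate, and perform photoredox Keck‑type allylation with allyl phenyl sulfone to reach 15.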